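- Each product takes up one partner, and the protic impurity quenches partner one for one, so count partner first. Substrate turns into intermediate A, which meets partner. Intermediates B and C are proposed side stations on the way.

| setting | theta | beta | Thursday's | Monday's |
|---|---|---|---|---|
| substrate | 0.40 M (fed, over 10 h) | 0.40 M (fed, over 10 h) | 0.40 M (fed, over 5.0 h) | 0.40 M (fed, over 10 h) |
| partner | 0.42 M | 0.92 M | 0.300 M | 0.600 M |
| protic impurity | 0.20 M | 0.20 M | 0.200 M | 0.200 M |
| temperature | −15 °C | 15 °C |  |  |
| remark | run made earlier | run made earlier | at −10 °C throughout | at −10 °C until 10 h, from then on at 40 °C |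
| time |  |  | 15 h | 15 h |

- theta (time / h: product / %, substrate / %): 1.33: 2.1, 7.6; 2.50: 9.6, 12.3; 4.00: 21.4, 15.2; 5.00: 29.2, 16.6; 6.00: 37.0, 14.6; 8.00: 51.8, 17.3
- beta (time / h: product / %, substrate / %): 0.133: 0, 0; 0.417: 4.0, 1.1; 0.667: 7.4, 0.9; 1.33: 13.6, 0.8; 2.00: 17.9, 1.2; 2.50: 23.8, 0.4

(each reading ± 1 percentage point)

- steps that have been proposed: partner + intermediate A -> product; partner + intermediate A -> intermediate B; substrate -> intermediate A; partner + protic impurity -> quenched reagent; partner + intermediate A <-> intermediate C; intermediate B -> product
- percentages count the whole charge, also what has not yet gone in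

1. the winner by amount of product, in percent of the substrate charged; "neither" if no more than 2 percentage points parts them (Thursday's / Monday's / neither)
2. how much product is there at the end, in percent of the substrate charged: Thursday's
3. how much product is there at the end, in percent of the substrate charged: Monday's

- Thursday's has a partner floor F of 25.0 %, meaning partner charge minus impurity charge, divided by substrate charge. It is the product left if the impurity takes its whole charge. With no quench, partner would allow 75.0 %, so partner is Thursday's limiting reagent.
- The first instants are the substrate's. In the theta run substrate reads 16.6 % at 5.00 h, so each portion lingers as substrate for about 1.66 h; that is the substrate's stay, and any wait as intermediate A comes on top of it.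
- The middle is a race for partner. Thursday's feed, 0.0800 M h⁻¹, is twice theta's, and at that pace it would use up the partner in 3.75 h. That window is shorter than theta's 10.5 h, so the impurity has less time.
- Theta's floor is 55.0 %, and its last product reading, 51.8 %, lies below it, so that reading does not reach the floor. At 8.00 h the feed has delivered 80.0 %, and 10.9 % of the charge reads as neither product nor substrate, a sign of material waiting for partner. I draw no rate for the quench from so few readings, so my own estimate for Thursday's is the middle of the bracket, 50.0 %.
- At the end of Monday's, the floor is >99.9 %, and its window of 15.0 h outlasts the 10 h feed. The warm stage should clear what still waits, so I expect >99.9 % and Monday's ahead.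
- The forecast named Monday's, with 25 % for Thursday's and 96 % for Monday's, on the ground that “The impurity appears to consume partner quickly”, and its Thursday's figure is lower than mine.
- The flasks give 46.1 % for Thursday's and 100 % for Monday's, so Monday's wins.

    partner + intermediate A → product (k = 0.370 L mol⁻¹ min⁻¹, Ea = 59.0 kJ mol⁻¹)
    partner + intermediate A → intermediate B (k = 0.0160 L mol⁻¹ min⁻¹, Ea = 66.0 kJ mol⁻¹)
    substrate → intermediate A (k = 0.0220 min⁻¹, Ea = 88.0 kJ mol⁻¹)
    partner + protic impurity → quenched reagent (k = 0.0270 L mol⁻¹ min⁻¹, Ea = 48.0 kJ mol⁻¹)
    partner + intermediate A ⇌ intermediate C (K = 0.960 L mol⁻¹, k = 0.0320 L mol⁻¹ min⁻¹, Ea = 64.0 kJ mol⁻¹, ΔH = −40.0 kJ mol⁻¹)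
    intermediate B → product (k = 0.00780 min⁻¹, Ea = 83.0 kJ mol⁻¹)
    (constants at −10 °C)

- At 3.25 h in Thursday's, the step to product drew partner 7.8 times as fast as the quench did. By 5.00 h partner stood at 0.288 % of its charge with 42.3 % of the impurity unquenched, which is 21.1 % of the substrate charge, and F plus that gives 46.1 %. A neighbour of Thursday's with 0.75 M of partner has F at 138 %, which predicts 20.0 % of its partner spare, and it ended with product at >99.9 % and 20.1 % of its partner left.

(The data are simulated from invented constants, and the scatter is random.)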